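The data come from a simulation from invented constants, and the scatter is random.

I began from a balance: if reagent adds to substrate once and to mono adduct a second time, then at equal charges the substrate fraction left, a, equals the bis fraction d plus the free-reagent fraction b, all as fractions of the charge.

| flask | substrate | reagent | remark | time |
|---|---|---|---|---|
| alder | 2 mM | 1 mM | run made earlier |  |
| oak | 2 mM | 4 mM | run made earlier |  |
| birch | 1 mM | 2 mM | run made earlier |  |
| flask | 2.0 mM | 2.00 mM |  | 15 min |

| run | time / min | mono adduct / % | substrate / % |
|---|---|---|---|
| alder | 1.33 | 40 | 57 |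
| alder | 4.00 | 49 | 50 |
| alder | 8.00 | 50 | 47 |
| alder | 10.0 | 46 | 47 |
| alder | 15.0 | 50 | 49 |
| oak | 1.33 | 60 | 7 |
| oak | 4.00 | 63 | 0 |
| oak | 8.00 | 65 | 0 |
| oak | 10.0 | 66 | 0 |
| oak | 15.0 | 69 | 0 |
| birch | 1.33 | 62 | 15 |
| birch | 4.00 | 71 | 1 |
| birch | 8.00 | 76 | 0 |
| birch | 10.0 | 74 | 2 |
| birch | 15.0 | 76 | 2 |

(standard deviation of a reading: 1.5 percentage points)

* equivalents of reagent to substrate, everything else as given, that leave most mono adduct at 15 min
* the amount of mono adduct then, in percent of the substrate charged
* the amount of mono adduct with the amounts as given

The alder run closed at 99.0% with reagent short, and its first reading gave s = 2.11 min⁻¹, the first addition's rate at this charge. In the oak run, once substrate read zero, mono adduct averaged 65.8%, so, calling the missing part bis adduct, I read g = 0.792, the bis ratio: bis fraction over mono fraction times free-reagent fraction, at this substrate charge.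

For the flask, g set to zero gave my upper bound, a shortfall of 1/(1+st) and mono adduct at 96.9%. Taking d = gb with mono counted whole, I got a = (1+g)/(st) and a shortfall a+d = (1+2g)/(st), so my lower bound was 91.8%. The forecast put mono adduct in this equal-charge flask at 82%, below that bracket, expecting that the over-added material “slowly feeds reagent back to the substrate”; for its best recipe, which lies outside the equal charges of my bracket, it gave 90% at 1.2 equiv.

The flask gave 92.7%, inside the bracket, and at best 93.4% at 1.05 equiv.

    substrate + reagent → mono adduct (k = 19.0 M⁻¹ s⁻¹)
    reagent + mono adduct ⇌ bis adduct (K = 420 M⁻¹, k = 19.0 M⁻¹ s⁻¹)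
    substrate → decomposition product (k = 7.10 × 10⁻⁵ s⁻¹)

At 15.0 min the bis step relaxed with a half-life of 0.142 min, shorter than the 15 min run, a pre-equilibrium, and the first addition used reagent at 0.046 of that step's forward rate. With the flask's mono adduct and free reagent, g gives bis adduct at 2.07%, and the flask held 2.24%. On a neighbour flask, with 3.4 mM of reagent at the same substrate charge and substrate taken as used up, g gives bis adduct at 25.9% and mono adduct at 74.1%; the computed flask held 73.1%, with substrate at 0%.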